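**Plan** (flavanone numbering: O1, C2, C3, C4, C4a, C5–C8, C8a; ring B primed)
1. The retrosynthesis cuts, in this order: the four MOM–O bonds, the aryl ether bond O1–C8a of ring C, the ketone bond C4–C4a, the C2–C3 bond, and the two aryl–prenyl bonds (at C8 and C5′).
2. Forward: rings A and B are bought as benzenes. Ring A fragment 6 (F on the future C8a, prenyl on C8, Br on C4a) and ring B fragment 14 (carrying C2, C3, C4) are made separately and joined at C4–C4a. Ring C is the only ring made, last, by O1–C8a closure, followed by deprotection.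
3. Stereochemistry: C2 is set as S by asymmetric transfer hydrogenation of the ring B β-keto amide (step 7). It is not touched afterwards, because ring C is closed at the O1–aryl bond and not at the O1–C2 bond.
4. Enabling feature: C8a of ring A is ortho to C4a, which carries the C4 carbonyl of ring C, so a C8a–F bond behaves as a vinylogous acyl fluoride. The ring A oxygens on C5 and C7 are both meta to C8a. Fluorine sits only on the carbon next to the C8 prenyl group, which fixes 8-prenyl over 6-prenyl closure, and the activating ketone is part of the target, so no helper group has to be removed.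

Key step: step 9

Assumption: compounds 1, 4, 7, 9 and 11 are taken as commercial; MOM is used on all four phenols because it survives organolithium, hydride and alkoxide steps and is removed without hydrogenation or strong Lewis acid, which the prenyl groups would not tolerate.

**Step 1**
Reactants: 1 5-fluorobenzene-1,3-diol
Product: 2 1-fluoro-3,5-bis(methoxymethoxy)benzene
Conditions: MOMCl (2.6 equiv), i-Pr2NEt (3 equiv), CH2Cl2, 0 to 20 °C
Reagents that add atoms: chloromethyl methyl ether, COCCl
Why: O-alkylation of both phenols with the α-chloro ether (MOM protection) should mask them as acetals that are stable to organolithiums and alkoxides and keep ring A free of phenoxide charge for the later SNAr.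

**Step 2**
Reactants: 2 1-fluoro-3,5-bis(methoxymethoxy)benzene
Product: 3 2,4-dibromo-3-fluoro-1,5-bis(methoxymethoxy)benzene
Conditions: NBS (2.05 equiv), MeCN, 0 to 20 °C, dark
Reagents that add atoms: N-bromosuccinimide, O=C1CCC(=O)N1Br
Why: electrophilic aromatic bromination should go twice to the two equivalent carbons that are para to one acetal oxygen and ortho to the other, i.e. the two carbons flanking fluorine (future C4a and C8), and spare the more hindered C–H between the two OMOM groups (future C6), as in the 4,6-dihalogenation of resorcinol diethers.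

**Step 3**
Reactants: 3 2,4-dibromo-3-fluoro-1,5-bis(methoxymethoxy)benzene; 4 1-bromo-3-methylbut-2-ene (prenyl bromide)
Product: 6 2-bromo-3-fluoro-1,5-bis(methoxymethoxy)-4-(3-methylbut-2-en-1-yl)benzene, via aryllithium 5 (not isolated)
Conditions: n-BuLi (1.0 equiv), THF, −78 °C; then CuBr·SMe2 (10 mol %), 4 (1.5 equiv), −78 to −30 °C
Reagents that add atoms: none
Why: bromine–lithium exchange at one of the two equivalent bromides followed by copper-catalysed SN2 allylation with prenyl bromide should desymmetrize 3 and place the unbranched prenyl group next to fluorine (future C8), the ortho-fluoroaryllithium being kept cold to prevent loss of LiF.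

**Step 4**
Reactants: 7 methyl 3-bromo-4,5-dihydroxybenzoate
Product: 8 methyl 3-bromo-4,5-bis(methoxymethoxy)benzoate
Conditions: MOMCl (2.6 equiv), i-Pr2NEt (3 equiv), CH2Cl2, 0 to 20 °C
Reagents that add atoms: chloromethyl methyl ether, COCCl
Why: MOM protection (O-alkylation) of the catechol should give the bis-acetal needed to carry ring B through the palladium, enolate and organometallic steps.

**Step 5**
Reactants: 8 methyl 3-bromo-4,5-bis(methoxymethoxy)benzoate; 9 tributyl(3-methylbut-2-en-1-yl)stannane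
Product: 10 methyl 3,4-bis(methoxymethoxy)-5-(3-methylbut-2-en-1-yl)benzoate
Conditions: Pd(PPh3)4 (5 mol %), DMF, 90 °C
Reagents that add atoms: none
Why: Stille coupling (oxidative addition of the aryl bromide to zerovalent palladium, transmetalation of the allylstannane, reductive elimination) should install the unbranched prenyl group at C5′ without touching the ester or the acetals.

**Step 6**
Reactants: 10 methyl 3,4-bis(methoxymethoxy)-5-(3-methylbut-2-en-1-yl)benzoate; 11 N-methoxy-N-methylacetamide
Product: 13 3-[3,4-bis(methoxymethoxy)-5-(3-methylbut-2-en-1-yl)phenyl]-N-methoxy-N-methyl-3-oxopropanamide, via lithium enolate 12 (not isolated)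
Conditions: 11 (2.2 equiv), LiN(i-Pr)2 (2.2 equiv), THF, −78 °C; then 10, −78 to −20 °C; aq NH4Cl
Reagents that add atoms: none
Why: crossed Claisen condensation of the amide enolate with the aryl ester should form the C2–C3 bond, two equivalents of enolate being used because the β-keto amide is more acidic than the acetamide.

**Step 7**
Reactants: 13 3-[3,4-bis(methoxymethoxy)-5-(3-methylbut-2-en-1-yl)phenyl]-N-methoxy-N-methyl-3-oxopropanamide
Product: 14 (3S)-3-[3,4-bis(methoxymethoxy)-5-(3-methylbut-2-en-1-yl)phenyl]-3-hydroxy-N-methoxy-N-methylpropanamide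
Conditions: RuCl[(S,S)-TsDPEN](p-cymene) (1 mol %), HCO2H/Et3N (5:2), DMF, 30 °C
Reagents that add atoms: none
Why: Noyori asymmetric transfer hydrogenation of the aryl ketone should set C2 as S, the (S,S)-diamine ligand delivering hydride to the same face as in the reduction of acetophenone to (S)-1-phenylethanol (aryl ranks above CH2 in both), while the prenyl alkene, the amide and the acetals are not reduced.

**Step 8**
Reactants: 6 2-bromo-3-fluoro-1,5-bis(methoxymethoxy)-4-(3-methylbut-2-en-1-yl)benzene; 14 (3S)-3-[3,4-bis(methoxymethoxy)-5-(3-methylbut-2-en-1-yl)phenyl]-3-hydroxy-N-methoxy-N-methylpropanamide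
Product: 17 (3S)-1-[2-fluoro-4,6-bis(methoxymethoxy)-3-(3-methylbut-2-en-1-yl)phenyl]-3-hydroxy-3-[3,4-bis(methoxymethoxy)-5-(3-methylbut-2-en-1-yl)phenyl]propan-1-one, via aryllithium 15 (not isolated), via magnesium alkoxide 16 (not isolated)
Conditions: 6 (1.3 equiv), n-BuLi (1.3 equiv), THF, −78 °C; 14, i-PrMgCl (1.0 equiv), THF, −20 °C; combine at −78 °C, warm to −40 °C; aq NH4Cl
Reagents that add atoms: none
Why: Weinreb ketone synthesis should form the C4–C4a bond by a single addition of the ring A aryllithium to the N-methoxy-N-methylamide, the hydroxyl being deprotonated beforehand with i-PrMgCl so that it does not quench the aryllithium, and C2 is not involved.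

**Step 9**
Reactants: 17 (3S)-1-[2-fluoro-4,6-bis(methoxymethoxy)-3-(3-methylbut-2-en-1-yl)phenyl]-3-hydroxy-3-[3,4-bis(methoxymethoxy)-5-(3-methylbut-2-en-1-yl)phenyl]propan-1-one
Product: 20 (2S)-5,7-bis(methoxymethoxy)-2-[3,4-bis(methoxymethoxy)-5-(3-methylbut-2-en-1-yl)phenyl]-8-(3-methylbut-2-en-1-yl)-2,3-dihydro-4H-chromen-4-one, via sodium alkoxide 18 (not isolated), via Meisenheimer adduct 19 (not isolated)
Conditions: NaH (1.0 equiv), THF, 0 °C; then DMF (10 vol %), 0 to 20 °C; pH 7 buffer at 0 °C
Reagents that add atoms: none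
Why: NaH removes the C2–OH proton and the alkoxide oxygen of 18 adds to C8a, the fluorine-bearing carbon ortho to the C4 ketone, to give cyclohexadienyl anion 19 with its charge spread over C4a, C6, C8 and the C4 carbonyl oxygen; loss of fluoride then restores ring A (addition–elimination SNAr). The closest known reaction type is the intramolecular SNAr O-arylation of alkoxides and enolates on ortho-fluoroaryl ketones used to make chromanones, chromones and flavones. Ring C closes in a 6-exo-trig mode, the C–F bond that is broken lying outside the new ring. No stereocenter is formed, and C2 should keep its S configuration because the O1–C2 bond is neither made nor broken, only the O1–aryl bond. The step needs site selectivity between the two carbons ortho to the ketone and chemoselectivity for SNAr over retro-aldol cleavage and E1cB dehydration of the aldolate: the first is secured because only C8a carries fluoride, a far better leaving group than the methoxymethoxide on C5, so O1 must end next to the C8 prenyl group; the second by the high effective molarity of a six-membered closure, one equivalent of base, the sodium counter-ion and low temperature. The MOM ethers on C5 and C7 are meta to C8a and keep ring A free of phenoxide charge, so they should not slow the substitution.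

**Step 10**
Reactants: 20 (2S)-5,7-bis(methoxymethoxy)-2-[3,4-bis(methoxymethoxy)-5-(3-methylbut-2-en-1-yl)phenyl]-8-(3-methylbut-2-en-1-yl)-2,3-dihydro-4H-chromen-4-one
Product: 21 (2S)-2-[3,4-dihydroxy-5-(3-methylbut-2-en-1-yl)phenyl]-5,7-dihydroxy-8-(3-methylbut-2-en-1-yl)-2,3-dihydro-4H-chromen-4-one
Conditions: HCl (3 M aq)/MeOH (1:9), 45 °C, argon
Reagents that add atoms: none
Why: acid-catalysed acetal methanolysis should remove the four MOM groups as dimethoxymethane, with dilute acid, moderate temperature and exclusion of air chosen so that the prenyl alkenes are not protonated onto the neighbouring C7 and C4′ phenols and the catechol is not oxidized; C2 epimerizes only by base-induced ring opening and should be retained.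

**Compound list**
1 | 5-fluorobenzene-1,3-diol | Oc1cc(O)cc(F)c1 | starting material
2 | 1-fluoro-3,5-bis(methoxymethoxy)benzene | COCOc1cc(F)cc(OCOC)c1 | intermediate
3 | 2,4-dibromo-3-fluoro-1,5-bis(methoxymethoxy)benzene | COCOc1cc(OCOC)c(Br)c(F)c1Br | intermediate
4 | 1-bromo-3-methylbut-2-ene (prenyl bromide) | CC(C)=CCBr | starting material
5 | [3-bromo-2-fluoro-4,6-bis(methoxymethoxy)phenyl]lithium | [Li]c1c(OCOC)cc(OCOC)c(Br)c1F | intermediate (not isolated)
6 | 2-bromo-3-fluoro-1,5-bis(methoxymethoxy)-4-(3-methylbut-2-en-1-yl)benzene | COCOc1cc(OCOC)c(CC=C(C)C)c(F)c1Br | intermediate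
7 | methyl 3-bromo-4,5-dihydroxybenzoate | COC(=O)c1cc(O)c(O)c(Br)c1 | starting material
8 | methyl 3-bromo-4,5-bis(methoxymethoxy)benzoate | COCOc1cc(C(=O)OC)cc(Br)c1OCOC | intermediate
9 | tributyl(3-methylbut-2-en-1-yl)stannane | CCCC[Sn](CCCC)(CCCC)CC=C(C)C | starting material
10 | methyl 3,4-bis(methoxymethoxy)-5-(3-methylbut-2-en-1-yl)benzoate | COCOc1cc(C(=O)OC)cc(CC=C(C)C)c1OCOC | intermediate
11 | N-methoxy-N-methylacetamide | CC(=O)N(C)OC | starting material
12 | lithium 1-[methoxy(methyl)amino]ethen-1-olate | C=C(O[Li])N(C)OC | intermediate (not isolated)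
13 | 3-[3,4-bis(methoxymethoxy)-5-(3-methylbut-2-en-1-yl)phenyl]-N-methoxy-N-methyl-3-oxopropanamide | COCOc1cc(C(=O)CC(=O)N(C)OC)cc(CC=C(C)C)c1OCOC | intermediate
14 | (3S)-3-[3,4-bis(methoxymethoxy)-5-(3-methylbut-2-en-1-yl)phenyl]-3-hydroxy-N-methoxy-N-methylpropanamide | COCOc1cc([C@@H](O)CC(=O)N(C)OC)cc(CC=C(C)C)c1OCOC | intermediate
15 | [2-fluoro-4,6-bis(methoxymethoxy)-3-(3-methylbut-2-en-1-yl)phenyl]lithium | [Li]c1c(OCOC)cc(OCOC)c(CC=C(C)C)c1F | intermediate (not isolated)
16 | chloromagnesium (1S)-1-[3,4-bis(methoxymethoxy)-5-(3-methylbut-2-en-1-yl)phenyl]-3-[methoxy(methyl)amino]-3-oxopropan-1-olate | COCOc1cc([C@@H](O[Mg]Cl)CC(=O)N(C)OC)cc(CC=C(C)C)c1OCOC | intermediate (not isolated)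
17 | (3S)-1-[2-fluoro-4,6-bis(methoxymethoxy)-3-(3-methylbut-2-en-1-yl)phenyl]-3-hydroxy-3-[3,4-bis(methoxymethoxy)-5-(3-methylbut-2-en-1-yl)phenyl]propan-1-one | COCOc1cc([C@@H](O)CC(=O)c2c(F)c(CC=C(C)C)c(OCOC)cc2OCOC)cc(CC=C(C)C)c1OCOC | intermediate
18 | sodium (1S)-3-[2-fluoro-4,6-bis(methoxymethoxy)-3-(3-methylbut-2-en-1-yl)phenyl]-3-oxo-1-[3,4-bis(methoxymethoxy)-5-(3-methylbut-2-en-1-yl)phenyl]propan-1-olate | COCOc1cc([C@@H]([O-])CC(=O)c2c(F)c(CC=C(C)C)c(OCOC)cc2OCOC)cc(CC=C(C)C)c1OCOC.[Na+] | intermediate (not isolated)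
19 | sodium (2S)-8a-fluoro-5,7-bis(methoxymethoxy)-2-[3,4-bis(methoxymethoxy)-5-(3-methylbut-2-en-1-yl)phenyl]-8-(3-methylbut-2-en-1-yl)-2,3-dihydro-8aH-chromen-4-olate (C8a configuration undefined) | COCOc1cc([C@@H]2CC([O-])=C3C(OCOC)=CC(OCOC)=C(CC=C(C)C)C3(F)O2)cc(CC=C(C)C)c1OCOC.[Na+] | intermediate (not isolated)
20 | (2S)-5,7-bis(methoxymethoxy)-2-[3,4-bis(methoxymethoxy)-5-(3-methylbut-2-en-1-yl)phenyl]-8-(3-methylbut-2-en-1-yl)-2,3-dihydro-4H-chromen-4-one | COCOc1cc([C@@H]2CC(=O)c3c(OCOC)cc(OCOC)c(CC=C(C)C)c3O2)cc(CC=C(C)C)c1OCOC | intermediate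
21 | (2S)-2-[3,4-dihydroxy-5-(3-methylbut-2-en-1-yl)phenyl]-5,7-dihydroxy-8-(3-methylbut-2-en-1-yl)-2,3-dihydro-4H-chromen-4-one | CC(C)=CCc1cc([C@@H]2CC(=O)c3c(O)cc(O)c(CC=C(C)C)c3O2)cc(O)c1O | target

**Step count**
Total: 10 steps. Longest linear sequence: 7 steps (steps 4, 5, 6, 7, 8, 9, 10, from 7).

**Steps most likely to fail**

Step 9. Retro-aldol cleavage and recombination of alkoxide 18, or E1cB loss of water to the chalcone, could erode the C2 configuration or divert material before ring closure; excess base could also reopen ring C of 20. The fallback sets out from 17 and comes back at 20. Oxidation of the carbinol with Dess–Martin periodinane (CH2Cl2, 0 °C) should give 1-[2-fluoro-4,6-bis(methoxymethoxy)-3-(3-methylbut-2-en-1-yl)phenyl]-3-[3,4-bis(methoxymethoxy)-5-(3-methylbut-2-en-1-yl)phenyl]propane-1,3-dione F1, which cannot undergo retro-aldol cleavage. K2CO3 in DMF at 60 °C should then form the same O1–C8a bond by SNAr of the enol oxygen, the standard flavone synthesis from 1-(2-fluoroaryl)-1,3-diketones, to give 5,7-bis(methoxymethoxy)-2-[3,4-bis(methoxymethoxy)-5-(3-methylbut-2-en-1-yl)phenyl]-8-(3-methylbut-2-en-1-yl)-4H-chromen-4-one F2. Enantioselective copper hydride 1,4-reduction of the chromone C2=C3 bond (Cu(OAc)2, DTBM-SEGPHOS, (EtO)2MeSiH, t-BuOH, toluene, 0 °C; ligand antipode chosen so that C2 becomes S), which should leave the isolated prenyl alkenes alone, returns the route to 20.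

Step 8. The di-ortho-substituted aryllithium 15 may deprotonate the amide α-CH2 instead of adding, or lose LiF to an aryne when the mixture is warmed to force addition. The fallback sets out from 14 and comes back at 17, replacing acyl substitution by addition to an aldehyde and reoxidation. Silylation (TBSOTf, 2,6-lutidine, CH2Cl2, −78 °C) should give (3S)-3-[3,4-bis(methoxymethoxy)-5-(3-methylbut-2-en-1-yl)phenyl]-3-[tert-butyl(dimethyl)silyloxy]-N-methoxy-N-methylpropanamide F3, and i-Bu2AlH (THF, −78 °C) should reduce the amide to (3S)-3-[3,4-bis(methoxymethoxy)-5-(3-methylbut-2-en-1-yl)phenyl]-3-[tert-butyl(dimethyl)silyloxy]propanal F4. Aryllithium 15 should add to the aldehyde within minutes at −78 °C to give (3S)-1-[2-fluoro-4,6-bis(methoxymethoxy)-3-(3-methylbut-2-en-1-yl)phenyl]-3-[3,4-bis(methoxymethoxy)-5-(3-methylbut-2-en-1-yl)phenyl]-3-[tert-butyl(dimethyl)silyloxy]propan-1-ol F5 as both C4 epimers. Dess–Martin periodinane should give (3S)-1-[2-fluoro-4,6-bis(methoxymethoxy)-3-(3-methylbut-2-en-1-yl)phenyl]-3-[3,4-bis(methoxymethoxy)-5-(3-methylbut-2-en-1-yl)phenyl]-3-[tert-butyl(dimethyl)silyloxy]propan-1-one F6, and HF·pyridine in THF/pyridine at 0 °C should remove the silyl group to give 17.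

Step 2. Site selectivity may be poor, with bromination at the carbon between the two OMOM groups (future C6) or a stop at the monobromide, because fluorine deactivates its ortho positions toward electrophiles. The fallback sets out from 2 and comes back at 3. Sterically controlled iridium-catalysed C–H borylation ([Ir(OMe)(cod)]2, 4,4′-di-tert-butyl-2,2′-bipyridine, B2pin2, THF, 80 °C), which prefers C–H bonds next to the small fluorine over the C–H between two OMOM groups, should give 2,2′-[2-fluoro-4,6-bis(methoxymethoxy)-1,3-phenylene]bis(4,4,5,5-tetramethyl-1,3,2-dioxaborolane) F7. Copper-mediated bromodeboronation (CuBr2, MeOH/H2O, 70 °C) should then give 3.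

**Further compounds**
F1 | step 9 | 1-[2-fluoro-4,6-bis(methoxymethoxy)-3-(3-methylbut-2-en-1-yl)phenyl]-3-[3,4-bis(methoxymethoxy)-5-(3-methylbut-2-en-1-yl)phenyl]propane-1,3-dione | COCOc1cc(C(=O)CC(=O)c2c(F)c(CC=C(C)C)c(OCOC)cc2OCOC)cc(CC=C(C)C)c1OCOC
F2 | step 9 | 5,7-bis(methoxymethoxy)-2-[3,4-bis(methoxymethoxy)-5-(3-methylbut-2-en-1-yl)phenyl]-8-(3-methylbut-2-en-1-yl)-4H-chromen-4-one | COCOc1cc(-c2cc(=O)c3c(OCOC)cc(OCOC)c(CC=C(C)C)c3o2)cc(CC=C(C)C)c1OCOC
F3 | step 8 | (3S)-3-[3,4-bis(methoxymethoxy)-5-(3-methylbut-2-en-1-yl)phenyl]-3-[tert-butyl(dimethyl)silyloxy]-N-methoxy-N-methylpropanamide | COCOc1cc([C@@H](O[Si](C)(C)C(C)(C)C)CC(=O)N(C)OC)cc(CC=C(C)C)c1OCOC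
F4 | step 8 | (3S)-3-[3,4-bis(methoxymethoxy)-5-(3-methylbut-2-en-1-yl)phenyl]-3-[tert-butyl(dimethyl)silyloxy]propanal | COCOc1cc([C@@H](O[Si](C)(C)C(C)(C)C)CC=O)cc(CC=C(C)C)c1OCOC
F5 | step 8 | (3S)-1-[2-fluoro-4,6-bis(methoxymethoxy)-3-(3-methylbut-2-en-1-yl)phenyl]-3-[3,4-bis(methoxymethoxy)-5-(3-methylbut-2-en-1-yl)phenyl]-3-[tert-butyl(dimethyl)silyloxy]propan-1-ol | COCOc1cc([C@@H](O[Si](C)(C)C(C)(C)C)CC(O)c2c(F)c(CC=C(C)C)c(OCOC)cc2OCOC)cc(CC=C(C)C)c1OCOC
F6 | step 8 | (3S)-1-[2-fluoro-4,6-bis(methoxymethoxy)-3-(3-methylbut-2-en-1-yl)phenyl]-3-[3,4-bis(methoxymethoxy)-5-(3-methylbut-2-en-1-yl)phenyl]-3-[tert-butyl(dimethyl)silyloxy]propan-1-one | COCOc1cc([C@@H](O[Si](C)(C)C(C)(C)C)CC(=O)c2c(F)c(CC=C(C)C)c(OCOC)cc2OCOC)cc(CC=C(C)C)c1OCOC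
F7 | step 2 | 2,2′-[2-fluoro-4,6-bis(methoxymethoxy)-1,3-phenylene]bis(4,4,5,5-tetramethyl-1,3,2-dioxaborolane) | COCOc1cc(OCOC)c(B2OC(C)(C)C(C)(C)O2)c(F)c1B3OC(C)(C)C(C)(C)O3
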